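## Structural features

The target is a biflavonoid in which C3 of a naringenin-type flavanone (ring A with hydroxyls at C5 and C7, ring C a dihydropyranone, a 4-hydroxyphenyl ring B on C2) is bonded directly to C3''' of ring B of a 5''-hydroxy-7''-methoxyflavone, ortho to the C4''' hydroxyl. The only stereocentres, C2 (S) and C3 (R), are neighbours on ring C and carry their aryl groups trans, and a check of the drawn structure confirms this connectivity and these descriptors. C3–H lies between the C4 ketone and an aryl ring and is therefore acidic: the trans isomer can be reached by equilibration, but any real base can expel the ring A phenoxide from the C3 enolate, open ring C to a chalcone-type enone and erase C2. Further fragile features are the five free phenols, one of them flanking the crowded C3–C3''' bond, and the chromone enone, which must survive nucleophiles and reduction. The real difficulty is to fix C2 in the absolute sense beside a labile C3 at a hindered junction, and then to unmask the phenols without base. The key step exploits two facts about ring C. C2 can be the methylene carbon of a ring A 4-alkoxybenzyl ether, bound to O1 and benzylic to the electron-rich ring B, so its C–H bonds are strongly hydridic. C3 sits between the C4 carbonyl and flavone ring B, exactly where the carbon of an aryl diazo ketone sits, so a carbene on C3 can insert into a C2–H bond and close ring C.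

## Logic of the disconnections

20 from 19: the five benzylic C–O bonds of the benzyl-type ethers are cut (three benzyl ethers, and the 4-benzyloxybenzyl ether on O5 at both of its oxygens). Hydrogenolysis is neutral, so all phenols are released in one operation that touches neither C2 nor C3. The forward step must leave the chromone C2''=C3'' bond and the benzylic C2–O1 bond intact.

19 from 18: the O–Si bond at O4''' is cut. This oxygen sits ortho to the carbene carbon in the key step, so it cannot carry a benzyl-type group, which would offer a competing C–H insertion to a five-membered ring. A triflate would be equally inert, but its removal needs hydroxide, which would enolise C3 and risk opening ring C. A triisopropylsilyl ether is removed by buffered fluoride instead. The forward step must keep the medium non-basic.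

18 from 16: the C2–C3 bond is cut. Ring C and both stereocentres disappear, and 16 is achiral with two interchangeable ortho 4-benzyloxybenzyl ethers. The forward step needs 1,6 C–H insertion to beat ylide formation, selection of one enantiotopic hydrogen by the catalyst, and equilibration of C3 to trans (through 17) without touching C2.

16 from 15: the C3=N2 bond is cut. The diazo group is introduced last, so the sensitive function is not carried through other chemistry. The forward step needs diazo transfer to a hindered but doubly activated methylene.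

15 from 5 and 14: the C3–C3''' bond is cut, giving two halves of similar size. Acylating a phloroglucinol with an ortho-hydroxyarylacetic acid was not adopted: the acid lactonises, the resulting ortho-hydroxybenzyl ketone cyclodehydrates to a benzofuran under Lewis acid, and four phenols would then have to be told apart. The forward step is an enolate arylation at a bromide flanked by a silyloxy group, and it must spare the chromone.

14 from 8 and 12: C4a''–C4'', C4''–C3'' and O1''–C2'' are cut. The pyranone is assembled carbonylatively from an aryl iodide and a terminal alkyne before any stereocentre exists. The forward step needs reaction at C–I only, with C–Br kept for the next union, and 6-endo closure (through 13).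

12 from 9 through 10 and 11: the C1'''–C(sp) bond and the O–Si bond are cut. Both lead back to the commercial 9. The forward steps rely on the rate difference between C–I and C–Br and on a silyl ether that survives mild K2CO3.

8 from 6 through 7: one O–CH2 bond and the C–I bond are cut. Iodinating the symmetric 6 first leaves only one regiochemical question, and the benzyl ether keeps the C5'' oxygen away from the carbenoid later. The forward steps need iodination between the two hydroxyls and a statistical mono-alkylation.

5 from 4 and 3, and 4 from 2 and 3: the two ortho O–CH2 bonds are cut in turn. These ethers must be identical 4-benzyloxybenzyl groups, because one of them supplies C2 and ring B and the carbenoid must find the same C–H bonds on either side. The first alkylation stops by itself at the chelated phenol of 4 under mild conditions. The second needs a stronger base system, and running it as a separate operation keeps 3, which ionises easily, from C-alkylating the electron-rich ring. The forward steps must favour O- over C-alkylation.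

2 from 1: the para O–CH2 bond is cut. This oxygen only needs a group that leaves with the others at the end, so plain benzyl is used, and it goes on first because this hydroxyl is the one not held by the acetyl group. The forward step must stop at mono-alkylation.

## Other disconnections considered

Alternative 1: The cut runs through O1–C2 and C3–C4 of ring C. A chiral phosphoric acid would dehydrate salicyl alcohol A1 to the ortho-quinone methide A2, hold it by hydrogen bonding, and let it add stilbene A3 in an inverse-demand hetero-Diels–Alder reaction to give flavan A4.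
- In its favour: both stereocentres arise in one suprafacial step, so the trans relation follows from the E alkene and not from a later equilibration. C3 is not enolisable when the ring forms, no diazo compound or metal is needed, and the polarity is matched (the carbon bearing the 4-alkoxyphenyl group takes the oxygen). On these points it is the better plan.
- Against it: 1,2-diaryl alkenes are weak partners compared with the styrenes, enol ethers and enamides that this catalysis normally uses. The doubly alkoxylated A2 is stabilised and may be consumed by A1 faster than by A3. A4 is at the wrong oxidation level: C4 must later be oxidised to the ketone in the presence of an equally activated C2–H bond and of benzyl ethers, and the acetate must then be cleaved from a base-sensitive flavanone.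
- Comparison: structurally both plans join two large fragments, and A3 should cost about as many steps as 15. Mechanistically a pericyclic step replaces a carbenoid insertion. In step economy the alternative loses at least two operations to the late C4 oxidation.

Alternative 2: The cut removes the flavone pyranone (C4a''–C4'', C4''–C3'', O1''–C2''). PdCl2(PPh3)2 would join iodide 7, CO and alkyne A5, and the ortho hydroxyl would close the ring 6-endo to give A6.
- In its favour: it is the most convergent option. The symmetric 7 is used without desymmetrisation and the C5'' hydroxyl emerges free, which saves step 5; here it is better. The reaction type is that of step 9, so on mechanism the two are equal.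
- Against it: the cut does not address the real problem, because A5 already contains C2 and C3 and must come from another stereocontrolled construction. If that were the carbenoid insertion, the benzyl ether ortho to the carbene carbon would offer a five-membered C–H insertion. The annulation would also expose a ring C that opens by β-elimination to a secondary amine and heat after the stereocentres exist.
- Comparison: the chosen plan runs the same annulation on achiral material and pays one statistical benzylation for the safety.

Alternative 3: The cut goes through flavone ring B (C2'''–C3''' and C1'''–C6'''). Diene A7 would add ethynylchromone A8 in a Diels–Alder reaction, and DDQ in the same flask would aromatise the adduct to A9.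
- In its favour: the silyloxy group should impose the para rule, so that the diene terminus next to the silyloxy-bearing carbon meets the terminal alkyne carbon. An alkyne raises no endo/exo question, and no palladium, CO or diazo compound is involved. A9 carries a silyl ether on O4''' as 18 does, so the endgame is equal.
- Against it: A7 is harder to make than the problem it solves. Its silyl dienol ether must be formed on a side chain at C3 of a stereodefined flavanone whose C3–H is both α to the ketone and allylic, so enolisation toward the ring, diene migration and ring opening all threaten. The alkyl substituent at the reacting diene terminus opposes the directing effect of the silyloxy group, C2 and C3 must still be set by another method, A8 is only a vinylogous ynone and would need heat, and DDQ may dehydrogenate C2–C3.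
- Comparison: structurally it builds the bridging arene and not ring C. Mechanistically it is thermal and uncatalysed, against a catalytic asymmetric insertion. In step economy it is a long linear sequence on chiral material.

Key step: step 12

Remark on the chemistry: the facial sense of Rh2(PTTL)4 (dirhodium tetrakis[N-phthaloyl-tert-leucinate]) on this substrate class cannot be predicted with certainty. The catalyst enantiomer that leads to (2S) would be assigned by a test reaction. Compounds 1, 3, 6 and 9 are taken to be commercial.

## Route

Step 1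
Reactants: 1 1-(2,4,6-trihydroxyphenyl)ethan-1-one
Product: 2 1-[4-(benzyloxy)-2,6-dihydroxyphenyl]ethan-1-one
Conditions: BnBr (1.0 equiv), K2CO3 (1.0 equiv), DMF, 0 °C to rt
Reagents that add atoms: benzyl bromide, BrCc1ccccc1
Why: Williamson etherification; the para hydroxyl is the most acidic and the only one not hydrogen-bonded to the acetyl group, so one equivalent of base and halide should alkylate it in preference to the two chelated ortho hydroxyls.

Step 2
Reactants: 2 1-[4-(benzyloxy)-2,6-dihydroxyphenyl]ethan-1-one; 3 4-benzyloxybenzyl chloride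
Product: 4 1-{4-(benzyloxy)-2-[(4-benzyloxyphenyl)methoxy]-6-hydroxyphenyl}ethan-1-one
Conditions: 3 (1.05 equiv), K2CO3, acetone, reflux
Reagents that add atoms: none
Why: Williamson etherification of one of two equivalent ortho phenols; once one is capped, the other holds the acetyl group in a strong hydrogen bond and should be left alone by K2CO3 in acetone, as in the familiar dialkylation of phloroacetophenone that stops at the 6-hydroxy compound.

Step 3
Reactants: 4 1-{4-(benzyloxy)-2-[(4-benzyloxyphenyl)methoxy]-6-hydroxyphenyl}ethan-1-one; 3 4-benzyloxybenzyl chloride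
Product: 5 1-{4-(benzyloxy)-2,6-bis[(4-benzyloxyphenyl)methoxy]phenyl}ethan-1-one
Conditions: 3 (1.3 equiv), Cs2CO3, DMF, 60 °C
Reagents that add atoms: none
Why: Williamson etherification of the remaining chelated phenol; Cs2CO3 in DMF breaks the hydrogen bond and gives a reactive phenoxide, and with only one phenoxide left on the ring O-alkylation should prevail over C-alkylation.

Step 4
Reactants: 6 5-methoxyresorcinol
Product: 7 2-iodo-5-methoxybenzene-1,3-diol
Conditions: I2 (1.0 equiv), NaHCO3, THF/H2O, 0 °C
Reagents that add atoms: iodine, [I][I]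
Why: Electrophilic aromatic iodination of the phenoxide; under NaHCO3 the position between the two hydroxyls (para to methoxy) should be attacked, as in the conversion of resorcinol into 2-iodoresorcinol, and one equivalent at 0 °C limits over-iodination.

Step 5
Reactants: 7 2-iodo-5-methoxybenzene-1,3-diol
Product: 8 3-(benzyloxy)-2-iodo-5-methoxyphenol
Conditions: BnBr (1.0 equiv), K2CO3, acetone, rt
Reagents that add atoms: benzyl bromide, BrCc1ccccc1
Why: Williamson mono-etherification of two equivalent phenols (statistical desymmetrisation); unreacted 7 and the dibenzyl ether should be separable and 7 recycled.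

Step 6
Reactants: 9 2-bromo-4-iodophenol
Product: 10 (2-bromo-4-iodophenoxy)triisopropylsilane
Conditions: TIPSCl, imidazole, DMF, rt
Reagents that add atoms: triisopropylsilyl chloride, CC(C)[Si](Cl)(C(C)C)C(C)C
Why: Imidazole-promoted silylation of a phenol; the triisopropylsilyl ether is the most base-stable common silyl ether and is meant to stay until step 13.

Step 7
Reactants: 10 (2-bromo-4-iodophenoxy)triisopropylsilane
Product: 11 {[3-bromo-4-(triisopropylsilyloxy)phenyl]ethynyl}trimethylsilane
Conditions: HC≡CSiMe3, PdCl2(PPh3)2 (2 mol %), CuI (4 mol %), Et3N, THF, rt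
Reagents that add atoms: ethynyltrimethylsilane, C#C[Si](C)(C)C
Why: Sonogashira coupling; at room temperature oxidative addition to C–I is far faster than to the C–Br bond, which is also shielded by the ortho silyloxy group.

Step 8
Reactants: 11 {[3-bromo-4-(triisopropylsilyloxy)phenyl]ethynyl}trimethylsilane
Product: 12 (2-bromo-4-ethynylphenoxy)triisopropylsilane
Conditions: K2CO3 (0.2 equiv), MeOH/THF, 0 °C
Reagents that add atoms: none
Why: Methoxide-catalysed protodesilylation of the alkynylsilane; the bulky aryl triisopropylsilyl ether should survive brief catalytic K2CO3 at 0 °C.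

Step 9
Reactants: 8 3-(benzyloxy)-2-iodo-5-methoxyphenol; 12 (2-bromo-4-ethynylphenoxy)triisopropylsilane
Product: 14 5-(benzyloxy)-2-[3-bromo-4-(triisopropylsilyloxy)phenyl]-7-methoxy-4H-chromen-4-one, via ortho-hydroxyaryl ynone 13 (not isolated)
Conditions: PdCl2(PPh3)2 (5 mol %), CO (5 bar), Et2NH, THF, 60 °C
Reagents that add atoms: carbon monoxide, [C-]#[O+]
Why: Carbonylative Sonogashira coupling followed by amine-mediated ring closure (the established flavone synthesis from 2-iodophenols, alkynes and CO): oxidative addition at C–I of 8, CO insertion and alkynylation give 13, Et2NH adds to the ynone and the phenol displaces it to close the pyranone 6-endo. CO pressure and the doubly ortho-substituted arylpalladium favour insertion over direct coupling, and the electron-rich, hindered C–Br bond should not react at 60 °C.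

Step 10
Reactants: 5 1-{4-(benzyloxy)-2,6-bis[(4-benzyloxyphenyl)methoxy]phenyl}ethan-1-one; 14 5-(benzyloxy)-2-[3-bromo-4-(triisopropylsilyloxy)phenyl]-7-methoxy-4H-chromen-4-one
Product: 15 5-(benzyloxy)-2-[3-(2-{4-(benzyloxy)-2,6-bis[(4-benzyloxyphenyl)methoxy]phenyl}-2-oxoethyl)-4-(triisopropylsilyloxy)phenyl]-7-methoxy-4H-chromen-4-one
Conditions: Pd2(dba)3 (2.5 mol %), XPhos (6 mol %), K3PO4, toluene, 90 °C
Reagents that add atoms: none
Why: Palladium-catalysed α-arylation of a methyl ketone enolate with an aryl bromide (Buchwald–Hartwig type), using a bulky biaryl phosphine (XPhos, 2-dicyclohexylphosphino-2',4',6'-triisopropylbiphenyl) for the ortho-substituted bromide. The 2,6-disubstituted aroyl group suppresses self-condensation, the more acidic product rests as its enolate and resists a second arylation, and the mild phosphate base should spare chromone and silyl ether.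

Step 11
Reactants: 15 5-(benzyloxy)-2-[3-(2-{4-(benzyloxy)-2,6-bis[(4-benzyloxyphenyl)methoxy]phenyl}-2-oxoethyl)-4-(triisopropylsilyloxy)phenyl]-7-methoxy-4H-chromen-4-one
Product: 16 5-(benzyloxy)-2-[3-(2-{4-(benzyloxy)-2,6-bis[(4-benzyloxyphenyl)methoxy]phenyl}-1-diazo-2-oxoethyl)-4-(triisopropylsilyloxy)phenyl]-7-methoxy-4H-chromen-4-one
Conditions: p-ABSA, DBU, MeCN/CH2Cl2, 0 °C to rt
Reagents that add atoms: 4-acetamidobenzenesulfonyl azide, CC(=O)Nc1ccc(cc1)S(=O)(=O)N=[N+]=[N-]
Why: Regitz diazo transfer to a deoxybenzoin-type methylene activated by both the aroyl and the aryl group: the DBU-generated enolate attacks the terminal azide nitrogen and the triazene fragments to diazo ketone and sulfonamide; p-ABSA is chosen as the safer sulfonyl azide.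

Step 12
Reactants: 16 5-(benzyloxy)-2-[3-(2-{4-(benzyloxy)-2,6-bis[(4-benzyloxyphenyl)methoxy]phenyl}-1-diazo-2-oxoethyl)-4-(triisopropylsilyloxy)phenyl]-7-methoxy-4H-chromen-4-one
Product: 18 (2S,3R)-7-(benzyloxy)-3-[5-(5-benzyloxy-7-methoxy-4-oxo-4H-chromen-2-yl)-2-(triisopropylsilyloxy)phenyl]-2-(4-benzyloxyphenyl)-5-[(4-benzyloxyphenyl)methoxy]chroman-4-one, via cis-flavanone 17 (not isolated)
Conditions: Rh2(PTTL)4 (2 mol %) of the enantiomeric series that gives 18, 4 Å MS, toluene, −40 to 0 °C, slow addition of 16; then Et3N (0.1 equiv), 0 °C to rt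
Reagents that add atoms: none
Why: Loss of N2 from 16 at an axial site of the dirhodium tetracarboxylate should give an electrophilic carbenoid stabilised by flavone ring B as donor and the ring A aroyl group as acceptor. It inserts in a 1,6 sense, through an asynchronous three-centre transition state with hydride-transfer character, into a C–H bond of an ortho OCH2Ar group, the most hydridic C–H bond within reach because that carbon is bound to oxygen and to a 4-alkoxyphenyl ring, and this forms C2–C3. The closest known reaction types are the insertion of ortho-alkoxyaryl diazo ketones into the ether C–H bond under divalent-rhodium carboxylates to give chroman-4-ones, and the Rh2(PTTL)4-catalysed insertion of aryldiazoacetates into benzylic ether C–H bonds. Ring C closes by C–C bond formation within a six-membered array (C3, C4, C4a, C8a, O1, C2), and no five-membered insertion exists on this side because the fifth atom is oxygen. C2 is set by the chiral phthalimido-carboxylate pocket, which distinguishes the two enantiotopic hydrogens of the methylene group (the two ortho ethers interchange by rotation about the aryl–carbonyl bond, so either gives the same product), and insertion occurs with retention at that carbon. C3 forms under kinetic control, probably cis as in 17, and is then brought to the diequatorial trans arrangement (3R) by amine-catalysed enolisation, which does not involve C2. The step needs insertion to win over oxonium ylide formation at the ring A ether oxygen and over any reaction at the ring B oxygen: carboxylate-bridged dirhodium catalysts at low temperature favour insertion into such activated C–H bonds, and the triisopropylsilyl ether offers no C–H bond on an oxygen-bound carbon, only shielded and unactivated methine hydrogens on silicon, and no usable lone pair (a ylide there would be four-membered).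

Step 13
Reactants: 18 (2S,3R)-7-(benzyloxy)-3-[5-(5-benzyloxy-7-methoxy-4-oxo-4H-chromen-2-yl)-2-(triisopropylsilyloxy)phenyl]-2-(4-benzyloxyphenyl)-5-[(4-benzyloxyphenyl)methoxy]chroman-4-one
Product: 19 (2S,3R)-7-(benzyloxy)-3-[5-(5-benzyloxy-7-methoxy-4-oxo-4H-chromen-2-yl)-2-hydroxyphenyl]-2-(4-benzyloxyphenyl)-5-[(4-benzyloxyphenyl)methoxy]chroman-4-one
Conditions: TBAF, AcOH, THF, 0 °C
Reagents that add atoms: none
Why: Fluoride-induced cleavage of the aryl silyl ether; acetic acid buffers fluoride and the released phenoxide so that no C3 enolate forms and ring C and both stereocentres stay intact, while benzyl-type ethers are inert.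

Step 14
Reactants: 19 (2S,3R)-7-(benzyloxy)-3-[5-(5-benzyloxy-7-methoxy-4-oxo-4H-chromen-2-yl)-2-hydroxyphenyl]-2-(4-benzyloxyphenyl)-5-[(4-benzyloxyphenyl)methoxy]chroman-4-one
Product: 20 (2S,3R)-5,7-dihydroxy-3-[2-hydroxy-5-(5-hydroxy-7-methoxy-4-oxo-4H-chromen-2-yl)phenyl]-2-(4-hydroxyphenyl)chroman-4-one
Conditions: H2 (1 atm), 10% Pd/C, EtOAc/MeOH, rt
Reagents that add atoms: none
Why: Catalytic hydrogenolysis of all five benzylic C–O bonds (three benzyl ethers and the 4-benzyloxybenzyl ether, the latter cleaved at both oxygens); at one atmosphere in neutral solvent the chromone double bond and the flavanone should persist and C2 and C3 are not touched.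

## Compound list

1 | 1-(2,4,6-trihydroxyphenyl)ethan-1-one | CC(=O)c1c(O)cc(O)cc1O | starting material
2 | 1-[4-(benzyloxy)-2,6-dihydroxyphenyl]ethan-1-one | CC(=O)c1c(O)cc(OCc2ccccc2)cc1O | intermediate
3 | 4-benzyloxybenzyl chloride | ClCc1ccc(OCc2ccccc2)cc1 | starting material
4 | 1-{4-(benzyloxy)-2-[(4-benzyloxyphenyl)methoxy]-6-hydroxyphenyl}ethan-1-one | CC(=O)c1c(O)cc(OCc2ccccc2)cc1OCc1ccc(OCc2ccccc2)cc1 | intermediate
5 | 1-{4-(benzyloxy)-2,6-bis[(4-benzyloxyphenyl)methoxy]phenyl}ethan-1-one | CC(=O)c1c(OCc2ccc(OCc3ccccc3)cc2)cc(OCc2ccccc2)cc1OCc1ccc(OCc2ccccc2)cc1 | intermediate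
6 | 5-methoxyresorcinol | COc1cc(O)cc(O)c1 | starting material
7 | 2-iodo-5-methoxybenzene-1,3-diol | COc1cc(O)c(I)c(O)c1 | intermediate
8 | 3-(benzyloxy)-2-iodo-5-methoxyphenol | COc1cc(O)c(I)c(OCc2ccccc2)c1 | intermediate
9 | 2-bromo-4-iodophenol | Oc1ccc(I)cc1Br | starting material
10 | (2-bromo-4-iodophenoxy)triisopropylsilane | CC(C)[Si](Oc1ccc(I)cc1Br)(C(C)C)C(C)C | intermediate
11 | {[3-bromo-4-(triisopropylsilyloxy)phenyl]ethynyl}trimethylsilane | CC(C)[Si](Oc1ccc(C#C[Si](C)(C)C)cc1Br)(C(C)C)C(C)C | intermediate
12 | (2-bromo-4-ethynylphenoxy)triisopropylsilane | CC(C)[Si](Oc1ccc(C#C)cc1Br)(C(C)C)C(C)C | intermediate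
13 | 1-[2-(benzyloxy)-6-hydroxy-4-methoxyphenyl]-3-[3-bromo-4-(triisopropylsilyloxy)phenyl]prop-2-yn-1-one | COc1cc(O)c(C(=O)C#Cc2ccc(O[Si](C(C)C)(C(C)C)C(C)C)c(Br)c2)c(OCc2ccccc2)c1 | intermediate
14 | 5-(benzyloxy)-2-[3-bromo-4-(triisopropylsilyloxy)phenyl]-7-methoxy-4H-chromen-4-one | COc1cc(OCc2ccccc2)c2c(=O)cc(-c3ccc(O[Si](C(C)C)(C(C)C)C(C)C)c(Br)c3)oc2c1 | intermediate
15 | 5-(benzyloxy)-2-[3-(2-{4-(benzyloxy)-2,6-bis[(4-benzyloxyphenyl)methoxy]phenyl}-2-oxoethyl)-4-(triisopropylsilyloxy)phenyl]-7-methoxy-4H-chromen-4-one | COc1cc(OCc2ccccc2)c2c(=O)cc(-c3ccc(O[Si](C(C)C)(C(C)C)C(C)C)c(CC(=O)c4c(OCc5ccc(OCc6ccccc6)cc5)cc(OCc5ccccc5)cc4OCc4ccc(OCc5ccccc5)cc4)c3)oc2c1 | intermediate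
16 | 5-(benzyloxy)-2-[3-(2-{4-(benzyloxy)-2,6-bis[(4-benzyloxyphenyl)methoxy]phenyl}-1-diazo-2-oxoethyl)-4-(triisopropylsilyloxy)phenyl]-7-methoxy-4H-chromen-4-one | COc1cc(OCc2ccccc2)c2c(=O)cc(-c3ccc(O[Si](C(C)C)(C(C)C)C(C)C)c(C(=[N+]=[N-])C(=O)c4c(OCc5ccc(OCc6ccccc6)cc5)cc(OCc5ccccc5)cc4OCc4ccc(OCc5ccccc5)cc4)c3)oc2c1 | intermediate
17 | (2S,3S)-7-(benzyloxy)-3-[5-(5-benzyloxy-7-methoxy-4-oxo-4H-chromen-2-yl)-2-(triisopropylsilyloxy)phenyl]-2-(4-benzyloxyphenyl)-5-[(4-benzyloxyphenyl)methoxy]chroman-4-one (2,3-cis) | COc1cc(OCc2ccccc2)c2c(=O)cc(-c3ccc(O[Si](C(C)C)(C(C)C)C(C)C)c([C@@H]4C(=O)c5c(OCc6ccc(OCc7ccccc7)cc6)cc(OCc6ccccc6)cc5O[C@@H]4c4ccc(OCc5ccccc5)cc4)c3)oc2c1 | intermediate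
18 | (2S,3R)-7-(benzyloxy)-3-[5-(5-benzyloxy-7-methoxy-4-oxo-4H-chromen-2-yl)-2-(triisopropylsilyloxy)phenyl]-2-(4-benzyloxyphenyl)-5-[(4-benzyloxyphenyl)methoxy]chroman-4-one (2,3-trans) | COc1cc(OCc2ccccc2)c2c(=O)cc(-c3ccc(O[Si](C(C)C)(C(C)C)C(C)C)c([C@H]4C(=O)c5c(OCc6ccc(OCc7ccccc7)cc6)cc(OCc6ccccc6)cc5O[C@@H]4c4ccc(OCc5ccccc5)cc4)c3)oc2c1 | intermediate
19 | (2S,3R)-7-(benzyloxy)-3-[5-(5-benzyloxy-7-methoxy-4-oxo-4H-chromen-2-yl)-2-hydroxyphenyl]-2-(4-benzyloxyphenyl)-5-[(4-benzyloxyphenyl)methoxy]chroman-4-one | COc1cc(OCc2ccccc2)c2c(=O)cc(-c3ccc(O)c([C@H]4C(=O)c5c(OCc6ccc(OCc7ccccc7)cc6)cc(OCc6ccccc6)cc5O[C@@H]4c4ccc(OCc5ccccc5)cc4)c3)oc2c1 | intermediate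
20 | (2S,3R)-5,7-dihydroxy-3-[2-hydroxy-5-(5-hydroxy-7-methoxy-4-oxo-4H-chromen-2-yl)phenyl]-2-(4-hydroxyphenyl)chroman-4-one | COc1cc(O)c2c(=O)cc(-c3ccc(O)c([C@H]4C(=O)c5c(O)cc(O)cc5O[C@@H]4c4ccc(O)cc4)c3)oc2c1 | target

## Step count and least certain steps

Total step count: 14. Longest linear sequence: 9 steps (steps 6 to 14, from 9 through 10, 11, 12, 14, 15, 16, 18 and 19 to 20).

Step 12, the key step. Four processes are the most likely failures:
- attack of a ring A ether oxygen on the carbenoid, followed by a 1,2-shift of the 4-benzyloxybenzyl group, which would contract the ring to a benzofuranone;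
- migration of the electron-rich ring A aryl group to the carbene carbon (Wolff-type rearrangement);
- weak discrimination of the enantiotopic hydrogens, because the twisted, hindered diaryl carbenoid may not sit in the catalyst pocket as simpler substrates do;
- ring opening by β-elimination during the C3 equilibration, which would erode C2.

The fallback forms O1–C2 instead and uses no carbenoid. From 15, chelation-controlled cleavage of one ortho ether with MgBr2·OEt2 in toluene/Et2O should give the ortho-hydroxy deoxybenzoin F1. Condensing F1 with 4-benzyloxybenzaldehyde under piperidine catalysis (aldol condensation, then oxa-Michael closure, the classical entry to 2,3-diarylchroman-4-ones) should give the racemic trans-flavanone F2 under thermodynamic control. Preparative chromatography on a chiral stationary phase would then supply 18, where the route is rejoined, at the cost of half the material.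

Step 10. Oxidative addition may be slow at the bromide next to the bulky silyloxy group, the ketone enolate may add to C2'' of the chromone, and the silyl group may transfer from O4''' to the neighbouring product enolate. The fallback changes the order of construction so that no chromone is present at the union. From 5 and 11, the same type of arylation should give the silylalkynyl deoxybenzoin F3. Catalytic K2CO3 in MeOH would give the terminal alkyne F4. Carbonylative annulation of F4 with 8, through the ynone F5, would return to the route at 15.

Step 9. Coupling without CO insertion followed by closure to a benzofuran, capture of the acylpalladium by the amine, 5-exo instead of 6-endo closure, and competing oxidative addition at C–Br are all possible. The fallback uses neither palladium nor CO. From 8, deprotonation and iodine–magnesium exchange with iPrMgCl followed by DMF should give the salicylaldehyde F6. The bromomagnesium acetylide of 12 (EtMgBr, THF) would add to F6 to give the propargylic alcohol F7. MnO2 would oxidise F7 to 13, and Et2NH in EtOH would close 13 to 14.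

Step 14. Saturation of the chromone C2''=C3'' bond, hydrogenolytic opening of the benzylic C2–O1 bond, and stalling at poorly soluble, partly deprotected stages are the risks. The fallback is non-reductive: from 19, BCl3 with pentamethylbenzene as cation scavenger in CH2Cl2 at −78 °C should cleave all benzyl-type ethers and give 20 directly, with no new intermediate.

Step 4. Iodination at C4 (between a hydroxyl and the methoxy group) instead of C2, and over-iodination, may lower the yield of 7. The fallback fixes the position by directed metalation. From 6, MOMCl and iPr2NEt should give the bis(methoxymethyl) ether F8. Lithiation with nBuLi between the two acetal oxygens and quenching with I2 would give the iodide F9. HCl in MeOH would release 7.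

Step 1. Alkylation may run on to an ortho hydroxyl before all of 1 is consumed, and the phloroglucinol-type phenoxide may be benzylated on carbon. The fallback reverses the logic and removes groups under chelation control. From 1, exhaustive benzylation (BnBr in excess, K2CO3, DMF, 80 °C) should give the tribenzyl ether F10. BCl3 (2.2 equiv) in CH2Cl2 at −78 °C, which binds the ketone and cleaves only the two ethers flanking it, would then give 2.

## Further compounds

F1 | step 12 | 5-(benzyloxy)-2-[3-(2-{4-(benzyloxy)-2-[(4-benzyloxyphenyl)methoxy]-6-hydroxyphenyl}-2-oxoethyl)-4-(triisopropylsilyloxy)phenyl]-7-methoxy-4H-chromen-4-one | COc1cc(OCc2ccccc2)c2c(=O)cc(-c3ccc(O[Si](C(C)C)(C(C)C)C(C)C)c(CC(=O)c4c(O)cc(OCc5ccccc5)cc4OCc4ccc(OCc5ccccc5)cc4)c3)oc2c1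
F2 | step 12 | racemic trans-flavanone, an equimolar mixture of 18 and its (2R,3S) enantiomer (the SMILES shows the (2R,3S) enantiomer) | COc1cc(OCc2ccccc2)c2c(=O)cc(-c3ccc(O[Si](C(C)C)(C(C)C)C(C)C)c([C@@H]4C(=O)c5c(OCc6ccc(OCc7ccccc7)cc6)cc(OCc6ccccc6)cc5O[C@H]4c4ccc(OCc5ccccc5)cc4)c3)oc2c1
F3 | step 10 | 1-{4-(benzyloxy)-2,6-bis[(4-benzyloxyphenyl)methoxy]phenyl}-2-[2-(triisopropylsilyloxy)-5-(trimethylsilylethynyl)phenyl]ethan-1-one | C[Si](C)(C)C#Cc1ccc(O[Si](C(C)C)(C(C)C)C(C)C)c(CC(=O)c2c(OCc3ccc(OCc4ccccc4)cc3)cc(OCc3ccccc3)cc2OCc2ccc(OCc3ccccc3)cc2)c1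
F4 | step 10 | 1-{4-(benzyloxy)-2,6-bis[(4-benzyloxyphenyl)methoxy]phenyl}-2-[5-ethynyl-2-(triisopropylsilyloxy)phenyl]ethan-1-one | C#Cc1ccc(O[Si](C(C)C)(C(C)C)C(C)C)c(CC(=O)c2c(OCc3ccc(OCc4ccccc4)cc3)cc(OCc3ccccc3)cc2OCc2ccc(OCc3ccccc3)cc2)c1
F5 | step 10 | 1-[2-(benzyloxy)-6-hydroxy-4-methoxyphenyl]-3-[3-(2-{4-(benzyloxy)-2,6-bis[(4-benzyloxyphenyl)methoxy]phenyl}-2-oxoethyl)-4-(triisopropylsilyloxy)phenyl]prop-2-yn-1-one | COc1cc(O)c(C(=O)C#Cc2ccc(O[Si](C(C)C)(C(C)C)C(C)C)c(CC(=O)c3c(OCc4ccc(OCc5ccccc5)cc4)cc(OCc4ccccc4)cc3OCc3ccc(OCc4ccccc4)cc3)c2)c(OCc2ccccc2)c1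
F6 | step 9 | 2-(benzyloxy)-6-hydroxy-4-methoxybenzaldehyde | COc1cc(O)c(C=O)c(OCc2ccccc2)c1
F7 | step 9 | 3-(benzyloxy)-2-{3-[3-bromo-4-(triisopropylsilyloxy)phenyl]-1-hydroxyprop-2-yn-1-yl}-5-methoxyphenol (racemic carbinol) | COc1cc(O)c(C(O)C#Cc2ccc(O[Si](C(C)C)(C(C)C)C(C)C)c(Br)c2)c(OCc2ccccc2)c1
F0 | step 14 | none | none
F8 | step 4 | 1-methoxy-3,5-bis(methoxymethoxy)benzene | COCOc1cc(OC)cc(OCOC)c1
F9 | step 4 | 2-iodo-5-methoxy-1,3-bis(methoxymethoxy)benzene | COCOc1cc(OC)cc(OCOC)c1I
F10 | step 1 | 1-[2,4,6-tris(benzyloxy)phenyl]ethan-1-one | CC(=O)c1c(OCc2ccccc2)cc(OCc2ccccc2)cc1OCc1ccccc1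
A1 | alternative 1 | 3,5-bis(benzyloxy)-2-(hydroxymethyl)phenol | OCc1c(O)cc(OCc2ccccc2)cc1OCc1ccccc1
A2 | alternative 1 | 3,5-bis(benzyloxy)-6-methylidenecyclohexa-2,4-dien-1-one | C=C1C(=O)C=C(OCc2ccccc2)C=C1OCc1ccccc1
A3 | alternative 1 | 2-[(E)-2-(4-benzyloxyphenyl)ethenyl]-4-(5-benzyloxy-7-methoxy-4-oxo-4H-chromen-2-yl)phenyl acetate | COc1cc(OCc2ccccc2)c2c(=O)cc(-c3ccc(OC(C)=O)c(/C=C/c4ccc(OCc5ccccc5)cc4)c3)oc2c1
A4 | alternative 1 | 4-(5-benzyloxy-7-methoxy-4-oxo-4H-chromen-2-yl)-2-[(2S,3R)-5,7-bis(benzyloxy)-2-(4-benzyloxyphenyl)chroman-3-yl]phenyl acetate | COc1cc(OCc2ccccc2)c2c(=O)cc(-c3ccc(OC(C)=O)c([C@H]4Cc5c(OCc6ccccc6)cc(OCc6ccccc6)cc5O[C@@H]4c4ccc(OCc5ccccc5)cc4)c3)oc2c1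
A5 | alternative 2 | (2S,3R)-5,7-bis(benzyloxy)-3-(2-benzyloxy-5-ethynylphenyl)-2-(4-benzyloxyphenyl)chroman-4-one | C#Cc1ccc(OCc2ccccc2)c([C@H]2C(=O)c3c(OCc4ccccc4)cc(OCc4ccccc4)cc3O[C@@H]2c2ccc(OCc3ccccc3)cc2)c1
A6 | alternative 2 | (2S,3R)-5,7-bis(benzyloxy)-3-[2-benzyloxy-5-(5-hydroxy-7-methoxy-4-oxo-4H-chromen-2-yl)phenyl]-2-(4-benzyloxyphenyl)chroman-4-one | COc1cc(O)c2c(=O)cc(-c3ccc(OCc4ccccc4)c([C@H]4C(=O)c5c(OCc6ccccc6)cc(OCc6ccccc6)cc5O[C@@H]4c4ccc(OCc5ccccc5)cc4)c3)oc2c1
A7 | alternative 3 | (2S,3R)-5,7-bis(benzyloxy)-2-(4-benzyloxyphenyl)-3-[(1Z)-2-(tert-butyldimethylsilyloxy)buta-1,3-dien-1-yl]chroman-4-one | C=C/C(O[Si](C)(C)C(C)(C)C)=C/[C@H]1C(=O)c2c(OCc3ccccc3)cc(OCc3ccccc3)cc2O[C@@H]1c1ccc(OCc2ccccc2)cc1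
A8 | alternative 3 | 5-(benzyloxy)-2-ethynyl-7-methoxy-4H-chromen-4-one | COc1cc(OCc2ccccc2)c2c(=O)cc(C#C)oc2c1
A9 | alternative 3 | (2S,3R)-5,7-bis(benzyloxy)-3-[5-(5-benzyloxy-7-methoxy-4-oxo-4H-chromen-2-yl)-2-(tert-butyldimethylsilyloxy)phenyl]-2-(4-benzyloxyphenyl)chroman-4-one | COc1cc(OCc2ccccc2)c2c(=O)cc(-c3ccc(O[Si](C)(C)C(C)(C)C)c([C@H]4C(=O)c5c(OCc6ccccc6)cc(OCc6ccccc6)cc5O[C@@H]4c4ccc(OCc5ccccc5)cc4)c3)oc2c1
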